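**Strategy.** Everything rests on disconnecting the two C15–O ester bonds by a 1,3-shift. The target's malonate is attached at C15, the CH2 end of each (E)-C13=C14 allyl system. Moving both acyloxy groups back to C13 reveals tertiary esters with C14=C15 vinyl groups, the oxidation pattern of sclareol's side chain. One palladium(II)-catalysed twofold allylic ester transposition therefore forms both C15–O bonds and both E-trisubstituted alkenes; the Δ7 decalin rings (A/B) are untouched and no ring is made. The precursor is bis(labda-7,14-dien-13-yl) malonate, built from a sclareol-derived Δ7 methyl ketone, vinylmagnesium bromide and Meldrum's acid.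

Key step: step 7

Remark on stereochemistry: labdane numbering is used; C5, C9 and C10 keep the sclareol configuration (5α-H, 9α-H, 10β-CH3) throughout, and C13 of compounds 9 and 11–14 is carried as both epimers because step 7 makes this carbon sp2, so their SMILES carry no C13 descriptor (the 13R,13'R diester is one component of 13).

Remark on the alkene installation: a free C8 cation next to the C13 ketone would be captured by the carbonyl oxygen to give the cyclic enol ether (sclareol oxide), so the C7=C8 bond is installed in two cation-free operations (steps 2 and 3).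

**Step 1**
Reactants: 1 (−)-sclareol
Product: 4 8α-hydroxy-14,15-dinorlabdan-13-one, via labdane-8α,13,14,15-tetrol 2 (not isolated), via 8α,13-dihydroxy-15-norlabdan-14-al 3 (not isolated)
Conditions: OsO4 (2 mol%), NaIO4 (4 equiv), NaHCO3, THF/H2O, rt
Reagents that add atoms: none
Why: Lemieux–Johnson oxidative cleavage: osmium-catalysed dihydroxylation of the only alkene and two periodate cleavages (the 14,15-diol, then the α-hydroxy aldehyde) should excise C15 and C14 and turn the C13 carbinol into the methyl ketone, while the hindered C8 tertiary alcohol and the ring stereocentres are not touched and the bicarbonate buffer keeps the δ-hydroxy ketone from dehydrating to its cyclic enol ether.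

**Step 2**
Reactants: 4 8α-hydroxy-14,15-dinorlabdan-13-one
Product: 6 14,15-dinorlabd-8(17)-en-13-one, via C8 chlorosulfite ester 5 (not isolated)
Conditions: SOCl2 (1.5 equiv), pyridine, CH2Cl2, −78 °C
Reagents that add atoms: none
Why: Pyridine-mediated E2-type dehydration through the equatorial 8α-chlorosulfite, for which only a C17 methyl hydrogen can become anti-periplanar, should give mainly the exocyclic alkene (any Δ7 isomer 7 formed is simply carried on) and avoids a free C8 cation.

**Step 3**
Reactants: 6 14,15-dinorlabd-8(17)-en-13-one
Product: 7 14,15-dinorlabd-7-en-13-one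
Conditions: Co(salen-tBu,tBu)Cl (3 mol%), PhSiH3 (6 mol%), benzene, rt
Reagents that add atoms: none
Why: Cobalt-hydride hydrogen-atom-transfer alkene isomerisation: reversible H-atom delivery to C17 gives the tertiary C8 radical, and back-abstraction from the accessible C7 methylene rather than the congested tertiary C9–H should move the double bond into the ring as the trisubstituted C7=C8 alkene under neutral, cation-free conditions that leave the ketone and the C9 configuration alone.

**Step 4**
Reactants: 7 14,15-dinorlabd-7-en-13-one; 8 vinylmagnesium bromide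
Product: 9 labda-7,14-dien-13-ol (both C13 epimers)
Conditions: CH2=CHMgBr, CeCl3, THF, −78 to 0 °C; aq NH4Cl
Reagents that add atoms: vinylmagnesium bromide (8), C=C[Mg]Br
Why: Grignard 1,2-addition (organocerium-assisted to suppress enolisation of the methyl ketone) should give the tertiary allylic alcohol; the distant decalin exerts no facial control, so both C13 epimers are expected and are used together because step 7 removes this stereocentre.

**Step 5**
Reactants: 9 labda-7,14-dien-13-ol; 10 Meldrum's acid
Product: 11 labda-7,14-dien-13-yl hydrogen malonate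
Conditions: Meldrum's acid (1.1 equiv), toluene, 80 °C
Reagents that add atoms: Meldrum's acid (10), CC1(C)OC(=O)CC(=O)O1
Why: Thermal alcoholysis of Meldrum's acid (acylal ring opening with loss of acetone) is the standard route to malonic half esters of tertiary alcohols and needs neither acid chloride nor strong acid, so the ionisable tertiary allylic C13–O bond should survive.

**Step 6**
Reactants: 11 labda-7,14-dien-13-yl hydrogen malonate; 9 labda-7,14-dien-13-ol (second equivalent)
Product: 13 bis(labda-7,14-dien-13-yl) malonate, via alkoxycarbonyl ketene 12 (not isolated)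
Conditions: DCC (1.2 equiv), CH2Cl2, 0 °C to rt
Reagents that add atoms: none
Why: Carbodiimide esterification of a malonic half ester, which proceeds by dehydration to the alkoxycarbonyl ketene and its addition to the alcohol, is known to acylate hindered tertiary alcohols at room temperature without acid or strong base and should deliver the symmetrical bis-tertiary diester as a mixture of C13 epimers.

**Step 7**
Reactants: 13 bis(labda-7,14-dien-13-yl) malonate
Product: 15 bis[(13E)-labda-7,13-dien-15-yl] malonate (CNP0113044.1), via mono-transposed mixed malonate 14 (not isolated)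
Conditions: PdCl2(MeCN)2 (10 mol%), p-benzoquinone (10 mol%), THF, rt, dark
Reagents that add atoms: none
Why: Pd(II) binds the C14=C15 vinyl group of each tertiary ester, the ester carbonyl oxygen adds anti to C15 to give a six-membered 1,3-dioxan-2-ylium intermediate with Pd on C14, and anti C13–O cleavage with loss of Pd(II) releases the primary ester and the C13=C14 alkene. The closest known reaction type is the Pd(II)-catalysed cyclisation-induced [3,3] transposition of tertiary allylic acetates, including sclareol-type C13 acetates, here run at both ends of one malonate with the second shift passing through the mono-transposed ester 14. No ring is closed in the product (the dioxanylium ring is only transient) and no stereocentre is created; C13 loses its configuration, so all C13 epimers of 13 converge. The step needs E geometry at both C13=C14 bonds and complete conversion at both ends: the chair intermediate that keeps the C12 chain equatorial leads to E, and the primary ester with a trisubstituted alkene is thermodynamically preferred over the vinyl tertiary ester, which drives both shifts. The trisubstituted C7=C8 ring alkenes are too hindered to bind Pd(II), and neutral Pd(II) kept oxidised by benzoquinone avoids π-allyl ionisation, so the malonate CH2 should not be allylated. Z-containing isomers are the expected minor products and would be removed on AgNO3-impregnated silica.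

**Compound list**
1 | (−)-sclareol, (13R)-labd-14-ene-8α,13-diol | C[C@@]1(O)CC[C@H]2C(C)(C)CCC[C@]2(C)[C@H]1CC[C@@](C)(O)C=C | starting material
2 | labdane-8α,13,14,15-tetrol (13R, C14 mixed) | C[C@@]1(O)CC[C@H]2C(C)(C)CCC[C@]2(C)[C@H]1CC[C@@](C)(O)C(O)CO | intermediate (not isolated)
3 | 8α,13-dihydroxy-15-norlabdan-14-al (C13 as in sclareol) | C[C@@]1(O)CC[C@H]2C(C)(C)CCC[C@]2(C)[C@H]1CC[C@@](C)(O)C=O | intermediate (not isolated)
4 | 8α-hydroxy-14,15-dinorlabdan-13-one | C[C@@]1(O)CC[C@H]2C(C)(C)CCC[C@]2(C)[C@H]1CCC(C)=O | intermediate
5 | 13-oxo-14,15-dinorlabdan-8α-yl chlorosulfite | C[C@@]1(OS(=O)Cl)CC[C@H]2C(C)(C)CCC[C@]2(C)[C@H]1CCC(C)=O | intermediate (not isolated)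
6 | 14,15-dinorlabd-8(17)-en-13-one | C=C1CC[C@H]2C(C)(C)CCC[C@]2(C)[C@H]1CCC(C)=O | intermediate
7 | 14,15-dinorlabd-7-en-13-one | CC1=CC[C@H]2C(C)(C)CCC[C@]2(C)[C@H]1CCC(C)=O | intermediate
8 | vinylmagnesium bromide | C=C[Mg]Br | starting material
9 | labda-7,14-dien-13-ol (13R/13S mixture) | CC1=CC[C@H]2C(C)(C)CCC[C@]2(C)[C@H]1CCC(C)(O)C=C | intermediate
10 | Meldrum's acid | CC1(C)OC(=O)CC(=O)O1 | starting material
11 | labda-7,14-dien-13-yl hydrogen malonate (C13 epimers) | CC1=CC[C@H]2C(C)(C)CCC[C@]2(C)[C@H]1CCC(C)(C=C)OC(=O)CC(=O)O | intermediate
12 | (labda-7,14-dien-13-yloxy)carbonyl ketene | CC1=CC[C@H]2C(C)(C)CCC[C@]2(C)[C@H]1CCC(C)(C=C)OC(=O)C=C=O | intermediate (not isolated)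
13 | bis(labda-7,14-dien-13-yl) malonate (C13 epimers, includes 13R,13'R) | CC1=CC[C@H]2C(C)(C)CCC[C@]2(C)[C@H]1CCC(C)(C=C)OC(=O)CC(=O)OC(C)(C=C)CC[C@H]1C(C)=CC[C@H]2C(C)(C)CCC[C@]12C | intermediate
14 | (13E)-labda-7,13-dien-15-yl labda-7,14-dien-13-yl malonate | CC1=CC[C@H]2C(C)(C)CCC[C@]2(C)[C@H]1CC/C(C)=C/COC(=O)CC(=O)OC(C)(C=C)CC[C@H]1C(C)=CC[C@H]2C(C)(C)CCC[C@]12C | intermediate (not isolated)
15 | bis[(13E)-labda-7,13-dien-15-yl] malonate | CC1=CC[C@H]2C(C)(C)CCC[C@]2(C)[C@H]1CC/C(C)=C/COC(=O)CC(=O)OC/C=C(\C)CC[C@H]1C(C)=CC[C@H]2C(C)(C)CCC[C@]12C | target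

**Totals.** Total step count: 7. Longest linear sequence: 7 steps (1 → 4 → 6 → 7 → 9 → 11 → 13 → 15; alcohol 9 enters twice, in steps 5 and 6).

**Steps most likely to fail**

1. Step 7. The double transposition may stall after one shift or give Z geometry at one or both C13=C14 bonds, because methyl and the C12 methylene differ little in size. Adventitious Pd(0) could also ionise the allylic malonate and start decarboxylative allylation. Fallback: set out from ketone 7 and build the E alkene by olefination instead of transposition. Horner–Wadsworth–Emmons reaction with triethyl phosphonoacetate/NaH in THF should give ethyl (13E)-labda-7,13-dien-15-oate F1, with the Z ester removed by chromatography. DIBAL-H in CH2Cl2 at −78 °C then gives (13E)-labda-7,13-dien-15-ol F2. Steglich esterification of two equivalents of F2 with malonic acid (DCC, cat. DMAP, CH2Cl2) rejoins the route at target 15.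

2. Step 3. Hydrogen-atom back-abstraction may occur at C9–H and give the tetrasubstituted C8=C9 isomer, or the isomerisation may stop short or reduce the alkene. The fallback also bypasses step 2, where cyclisation to the enol ether could intrude. Fallback: set out from hydroxy ketone 4 and remove the carbonyl trap before an ionic dehydration. NaBH4 in MeOH gives 14,15-dinorlabdane-8α,13-diol F3. Ac2O/pyridine acetylates only the secondary alcohol to give 8α-hydroxy-14,15-dinorlabdan-13-yl acetate F4. Acid-catalysed E1 dehydration (cat. TsOH, benzene, warm) then gives 14,15-dinorlabd-7-en-13-yl acetate F5, with the C8=C9 isomer separated on AgNO3–silica. K2CO3/MeOH gives 14,15-dinorlabd-7-en-13-ol F6, and Dess–Martin oxidation rejoins the route at ketone 7.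

3. Step 5. Heating the tertiary allylic alcohol with the acidic acylal may cause ionisation or elimination at C13, and the half ester may decarboxylate on warming. Fallback: set out from alcohol 9 and form the malonate C–C bond by a crossed Claisen-type acylation, avoiding the free half acid. One portion of 9 is acetylated (Ac2O, Et3N, cat. DMAP) to labda-7,14-dien-13-yl acetate F7. A second portion is converted with NaH then carbonyldiimidazole in THF into labda-7,14-dien-13-yl imidazole-1-carboxylate F8. The lithium enolate of F7 (LiHMDS, 2.2 equiv, THF, −78 °C) is acylated by F8, which rejoins the route at diester 13 and bypasses 11 and step 6.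

**Further compounds**
F1 | step 7 | ethyl (13E)-labda-7,13-dien-15-oate | CCOC(=O)/C=C(\C)CC[C@H]1C(C)=CC[C@H]2C(C)(C)CCC[C@]12C
F2 | step 7 | (13E)-labda-7,13-dien-15-ol | OC/C=C(\C)CC[C@H]1C(C)=CC[C@H]2C(C)(C)CCC[C@]12C
F3 | step 3 | 14,15-dinorlabdane-8α,13-diol (C13 epimers) | C[C@@]1(O)CC[C@H]2C(C)(C)CCC[C@]2(C)[C@H]1CCC(C)O
F4 | step 3 | 8α-hydroxy-14,15-dinorlabdan-13-yl acetate (C13 epimers) | C[C@@]1(O)CC[C@H]2C(C)(C)CCC[C@]2(C)[C@H]1CCC(C)OC(C)=O
F5 | step 3 | 14,15-dinorlabd-7-en-13-yl acetate (C13 epimers) | CC1=CC[C@H]2C(C)(C)CCC[C@]2(C)[C@H]1CCC(C)OC(C)=O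
F6 | step 3 | 14,15-dinorlabd-7-en-13-ol (C13 epimers) | CC1=CC[C@H]2C(C)(C)CCC[C@]2(C)[C@H]1CCC(C)O
F7 | step 5 | labda-7,14-dien-13-yl acetate (C13 epimers) | CC1=CC[C@H]2C(C)(C)CCC[C@]2(C)[C@H]1CCC(C)(C=C)OC(C)=O
F8 | step 5 | labda-7,14-dien-13-yl 1H-imidazole-1-carboxylate (C13 epimers) | CC1=CC[C@H]2C(C)(C)CCC[C@]2(C)[C@H]1CCC(C)(C=C)OC(=O)n1ccnc1
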